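The numbers of this flask were drawn at random within sensible limits; the run is a simulation.

If over-reaction takes each target molecule at a fixed rate from its birth, the share of target in a flask shows how old its target is.

    partner → decomposed reagent (k1 = 0.23 /min)
    target → over-reaction product (k2 = 0.0091 /min)
    substrate + partner → target (k3 = 3.8 × 10⁻⁴ /M/min)
    substrate + partner + target → 2 target (k4 = 11 /M²/min)

the same everywhere: time 80 min

| charge | substrate | partner | remark |
|---|---|---|---|
| dusk | 0.25 M | 0.225 M (fed, over 1.0 h) | all else is in the flask from the start; the feed brings no volume worth counting |
| spring | 0.25 M (fed, over 1.0 h) | 0.225 M | all else is in the flask from the start; the feed brings no volume worth counting |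
| summer | 0.25 M | 0.225 M | everything together at the start |

- the flask that comes out highest in share of target in target plus over-reaction product, or "all alike" when all lie within 1.5 percentage points (dusk / spring / summer / all alike)
- share of target in target plus over-reaction product at the end, dusk
- share of target in target plus over-reaction product at the end, spring
- share of target in target plus over-reaction product at the end, summer

I began with the target's lifetime against over-reaction, 110 min. The share is close to the exponential of minus the mean age over this lifetime. So I reckoned ages from rates.

In summer each target molecule at the start bred more target (autocatalysis) at 0.619 /min. Decay of partner slowed that rate with a lifetime of 4.35 min, far shorter than the target's. So I put the summer target's birth about one partner lifetime in. Its age was then 75.7 min and its share 50.2%. Spring holds its partner from the start, and that lifetime is far shorter than the feed, so I put spring near summer.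

In dusk the feed held c(partner) near 0.0163 M. That slowed the breeding rate by a factor 13.8, to 0.0448 /min. A stock growing exponentially has a mean age of one growth time, here 22.3 min, which is shorter than the feed. Adding the 20.0 min after the feed gave an age of 42.3 min and a share of 68.0%.

The forecast chose dusk, with 73.5% for dusk, 52.4% for spring and 51.5% for summer. Its ground was that “feeding the partner in dusk keeps it alive for the full hour”. My dusk share stood below its range.

The flasks gave 73.5% for dusk, 52.5% for spring and 51.6% for summer, so dusk came highest, and the forecast held. Shortening the dusk feed to 18.0 min gave 56.9%, lower than with the feed of 1.0 h. Read through the lifetime, the dusk target was 33.8 min old, younger than I had reckoned.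

For a dusk flask charged with 0.56 M of partner, the growth time became 8.96 min, so the age was 29.0 min and the share 76.8%. The computed share was 79.2%.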